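## Analysis of the target

The target is a cis-fused decalin of the eudesmane type. Ring A is C1, C2, C3, C4, C5, C10 and ring B is C5, C6, C7, C8, C9, C10, with a C8 ketone, a C7 isopropyl group, a C10 methyl group, a C4 methyl/acetoxy carbon and a C3 epoxyangelate. The ring stereocentres are C3 (R), C4 (S), C5 (S), C7 (R) and C10 (R), and the ester side chain carries two more (2S,3S). H5, the C10 methyl group and the C7 isopropyl group lie on one face (β). The two ring oxygens at C3 and C4 are cis to each other on the opposite, concave face (α), and the C4 methyl group is β. In the preferred chair–chair conformer the isopropyl group and the C3 oxygen are equatorial and the C4 acetoxy group is axial. Sensitive groups are the glycidic ester epoxide (acid, nucleophiles), the hindered tertiary acetate next to a second ester (elimination, acyl migration as long as one hydroxyl is free) and the ketone with its epimerisable C7. The hard parts are the vicinal C5 (tertiary) and C10 (quaternary) fusion centres in a cis relation with defined relation to C7, and a tertiary oxygen at C4 on the concave face. The strategy rests on one feature: C5 is α to C4, which can be at the carboxyl oxidation level, and C10 is the far end of a C8–C9=C10 allyl unit whose C8 carries oxygen. A C4 carboxylate esterified at the C8 oxygen (a δ-lactone through C5, C6, C7) therefore makes C5 and C10 the termini of a 1,5-diene.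

## Retrosynthetic reasoning

**Ketone and esters (40 ⇐ 39 ⇐ 38 ⇐ 37 ⇐ 31 + 35).** The C8 ketone is taken back to a silyl-protected alcohol (39, 38), so that C7 cannot epimerise while ring A is still open. In the closed bicycle the natural C7 configuration is the equatorial, favoured one, so oxidation can come last. The two C–O acyl bonds are cut next: first the tertiary acetate (38 ⇐ 37), then the C3 ester (37 ⇐ 31 + 35). The secondary equatorial hydroxyl of cis-diol 31 is acylated first with the bulky, poorly migrating epoxy acid, so no free hydroxyl ever sits next to an acetate.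

**Epoxy acid (35 ⇐ 34 ⇐ 33 ⇐ 32).** Epoxidising an angelate on the decalin would give both epoxide diastereomers, so the side chain is made separately as a single enantiomer. The carboxyl group of 35 is taken back to the primary alcohol 34, whose epoxide comes from reagent-controlled epoxidation of the (Z)-allylic alcohol 33, the reduction product of 32.

**C3 and C4 oxygens (31 ⇐ 30 ⇐ 29 ⇐ 28 ⇐ 27).** Both C–O bonds are cut back to the C3=C4 alkene of 27. Direct cis-dihydroxylation would occur on the open convex β face and put the C4 oxygen on the wrong side. The C4 oxygen is therefore introduced with inversion, by trans-diaxial opening of the β-epoxide 28 at the tertiary carbon (29). C3 is then corrected by oxidation (30) and axial hydride delivery (31).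

**Ring A (27 ⇐ 26 ⇐ 25 ⇐ 24 ⇐ 23 ⇐ 21).** The C3=C4 bond is cut by ring-closing metathesis to diene 26. Its two alkenes come from the C3 aldehyde and C4 methyl ketone of 25. The aldehyde comes from the benzyl-protected chain end (24, 23), and the methyl ketone from the C4 ester of 21. Cutting here uses the two cis appendages on C5 and C10 directly and needs no new stereocentre.

**C8 oxygen (21 ⇐ 20 ⇐ 18 ⇐ 17).** The C8–O bond is cut back to the C8=C9 alkene of 18 by hydroboration. C9 is flanked by the quaternary C10, so boron should go to C8. This is done while the alkene is the only one in the molecule and on the methyl ester 18, because the free acid 17 would itself be reduced.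

**Key disconnection (17 ⇐ 14).** The C5–C10 bond is cut and the C8–O bond re-formed, which turns cyclohexene acid 17 into the cis-5,6-disubstituted δ-lactone 14. One carbinol centre (C8) and the (E)-alkene geometry are traded for the C5/C10 pair by a stereospecific [3,3] shift. The alkene left at C8=C9 marks the site of the ketone, and the carboxyl carbon is C4. No other cut of ring B gives both fusion centres from one pre-set stereocentre.

**Lactone (14 ⇐ 13 ⇐ 11).** The lactone carbonyl is taken back to the lactol 13, and the C4–C5 bond is cut by a one-carbon homologation of the vinyl group of 11. The ring then closes by itself on the C8 hydroxyl.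

**C7–C8 bond (11 ⇐ 6 + 7).** The cis-lactone needs the syn relation between the C7 isopropyl group and the C8 oxygen. Adding an alkenyl metal to an α-isopropyl aldehyde would follow the Felkin–Anh model and give mainly the anti isomer, hence the trans-lactone, so that bond is not used. The C7–C8 bond is instead formed by a (Z)-γ-substituted allylboron addition to enal 6, with the allyl unit derived from alkene 7. The closed transition state gives syn, and the chiral boron ligands set the absolute configuration.

**Enal (6 ⇐ 5 ⇐ 2 ⇐ 1).** The C10 methyl–carbon bond and the C8–C9 bond are cut by syn-carbometalation of alkyne 2 and one-carbon trapping (5). This fixes the (E)-geometry that later decides C10. Alkyne 2 is the benzyl ether of 1.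

## Alternatives that were turned down

**Alternative 1:** Disconnection of C5–C10 and C8–C9 together, by an intramolecular Diels–Alder reaction. In the forward direction the acyclic trienone A2, an isopropenyl ketone tethered through the C3/C4 acetonide to a 1-silyloxy-2-isopropyl diene, would cyclise to the cis-fused decalin A1. In its favour, two C–C bonds, both rings and the quaternary C10 form in one step from a convergent precursor; on bond and ring economy it is stronger than the chosen route. Against it for this target: the dienophile is 1,1-disubstituted and the diene trisubstituted, so the reacting ends are crowded. The ring fusion and the facial sense depend on how the tether folds around the remote acetonide, not on a stereospecific element. A1 also carries a C1 ketone that the target lacks, C7 is still sp2 and would be set later by a hydrogenation of uncertain facial sense, and C8 needs a redox adjustment. The chosen strategy forms only one bond and one ring in its key step, but it transfers chirality stereospecifically to C5 and C10 with C7 already fixed, and it leaves functionality only where the target has it.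

**Alternative 2:** Disconnection of C3–C4 by a ketyl–carbonyl (pinacol) coupling with divalent samarium (SmI2). The keto aldehyde A4 would close ring A to the cis-diol A3. In its favour, one step forms ring A and installs both oxygens in the cis relation; this is clearly shorter than the five steps (metathesis, epoxidation, hydrolysis, oxidation, reduction) used here. Against it: it does not address the C5/C10 pair, which must already be present in A4. The diol can form on either face, and the required isomer has the C4 hydroxyl axial on the concave face, which a chelated coupling does not secure. C5 is also α to the ketone during the reduction. The chosen strategy solves the fusion centres and fixes C4 by an invertive epoxide opening whose outcome follows from the conformation. A4 is a close relative of intermediate 25, so the two approaches differ only in how ring A is closed.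

**Alternative 3:** Disconnection of C1–C10 by a cathodic enone–enone hydrocyclisation. Reduction of the vinyl ketone in A6 would give a radical anion whose β-carbon (C1) adds to C10 of the ring B enone and gives the hydroxy diketone A5. In its favour, the quaternary centre is formed with the C3 and C8 carbonyls and the C4 hydroxyl already in place, so its oxidation-state economy is better than that of the chosen route. Against it: the bond forms at a β,β-disubstituted enone carbon, which is slow, and the cis fusion rests on a kinetic preference. C5 in A6 is vinylogously enolisable. The reduced α-hydroxy ketone can lose its C4 oxygen, and the vinyl ketone can dimerise or polymerise. The two ketones of A5 must then be told apart. The chosen strategy is longer after the key step but sets C10 relative to C5 by a concerted shift with no competing pathway of similar energy.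

Key step: step 7

Remark on the chemistry: the hydroboration product 20 is drawn with the C8 hydroxyl trans to the isopropyl group. This centre becomes the ketone in step 26, so its configuration does not reach the target. Lactol 13 is an anomeric mixture and is used as such.

## Route

Step 1
Reactants: 1 pent-4-yn-1-ol
Product: 2 5-(benzyloxy)pent-1-yne
Conditions: NaH, BnBr, Bu4NI (cat.), THF, 0 °C → rt
Reagents that add atoms: benzyl bromide, BrCc1ccccc1
Why: Williamson etherification of the primary alkoxide; the benzyl ether survives the organometallic steps and is removed in step 12, when no alkene is present.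

Step 2
Reactants: 2 5-(benzyloxy)pent-1-yne
Product: 5 (2E)-6-(benzyloxy)-3-methylhex-2-en-1-ol, via alkenylalane 3 (not isolated), via lithium alkenylalanate 4 (not isolated)
Conditions: Me3Al, Cp2ZrCl2 (20 mol %), CH2Cl2, 0 °C → rt; then n-BuLi, THF, −78 °C; (CH2O)n, −78 °C → rt; 1 M HCl
Reagents that add atoms: trimethylaluminium, C[Al](C)C; formaldehyde (as paraformaldehyde), C=O
Why: Negishi zirconium-catalysed syn-carboalumination puts methyl on the internal and aluminium on the terminal alkyne carbon; the alanate adds to formaldehyde with retention, which fixes the (E)-trisubstituted alkene that later decides C10.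

Step 3
Reactants: 5 (2E)-6-(benzyloxy)-3-methylhex-2-en-1-ol
Product: 6 (2E)-6-(benzyloxy)-3-methylhex-2-enal
Conditions: MnO2, CH2Cl2, rt
Reagents that add atoms: none
Why: Selective oxidation of the allylic alcohol by MnO2; the neutral heterogeneous conditions should leave the alkene geometry and the benzyl ether untouched.

Step 4
Reactants: 6 (2E)-6-(benzyloxy)-3-methylhex-2-enal; 7 (2Z)-4-methylpent-2-ene
Product: 11 (3S,4R,5E)-9-(benzyloxy)-6-methyl-3-(propan-2-yl)nona-1,5-dien-4-ol, via allylpotassium 8 (not isolated), via allylborane 9 (not isolated), via borinate 10 (not isolated)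
Conditions: 7, n-BuLi, KOt-Bu, THF, −78 → −50 °C; (+)-Ipc2BOMe, −78 °C; BF3·OEt2; 6, −78 °C; then NaOH, H2O2, 0 °C → rt
Reagents that add atoms: none
Why: Brown allylboration with a (Z)-γ-substituted allyldiisopinocampheylborane through a Zimmerman–Traxler chair: the (Z)-geometry, kept by metalating the methyl group of 7 at low temperature, gives the syn C7/C8 relation; the isopinocampheyl groups of the (−)-α-pinene series deliver the allyl unit to the Re face of the aldehyde, which sets C8 (R) and with it C7.

Step 5
Reactants: 11 (3S,4R,5E)-9-(benzyloxy)-6-methyl-3-(propan-2-yl)nona-1,5-dien-4-ol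
Product: 13 (5R,6R)-6-[(1E)-5-(benzyloxy)-2-methylpent-1-en-1-yl]-5-(propan-2-yl)oxan-2-ol, via hydroxy aldehyde 12 (not isolated)
Conditions: Rh(acac)(CO)2 (2 mol %), BIPHEPHOS (4 mol %), CO/H2 (1:1, 5 bar), THF, 60 °C
Reagents that add atoms: carbon monoxide, [C-]#[O+]
Why: Linear-selective hydroformylation of the monosubstituted alkene (the trisubstituted alkene is too hindered to react) adds C4; the δ-hydroxy aldehyde closes by itself to the six-membered lactol.

Step 6
Reactants: 13 (5R,6R)-6-[(1E)-5-(benzyloxy)-2-methylpent-1-en-1-yl]-5-(propan-2-yl)oxan-2-ol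
Product: 14 (5R,6R)-6-[(1E)-5-(benzyloxy)-2-methylpent-1-en-1-yl]-5-(propan-2-yl)oxan-2-one
Conditions: TEMPO (10 mol %), PhI(OAc)2, CH2Cl2, rt
Reagents that add atoms: none
Why: Oxoammonium oxidation of the lactol to the δ-lactone under neutral conditions that leave the allylic C8–O bond and the alkene alone; no stereocentre is touched.

Step 7
Reactants: 14 (5R,6R)-6-[(1E)-5-(benzyloxy)-2-methylpent-1-en-1-yl]-5-(propan-2-yl)oxan-2-one
Product: 17 (1S,2R,5R)-2-[3-(benzyloxy)propyl]-2-methyl-5-(propan-2-yl)cyclohex-3-ene-1-carboxylic acid, via silyl ketene acetal 15 (not isolated), via silyl ester 16 (not isolated)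
Conditions: LiN(i-Pr)2, TBSCl, HMPA, THF, −78 °C; then PhMe, 105 °C; then 1 M HCl, THF, rt
Reagents that add atoms: none
Why: LiN(i-Pr)2 removes a C5 proton and the enolate is O-silylated in situ to the cyclic ketene acetal 15, whose ring fixes the geometry of the C4=C5 bond. On heating, 15 undergoes a [3,3]-sigmatropic (Ireland–Claisen) shift: C5 bonds to C10, the C8–O bond breaks and the double bond moves to C8=C9, which leaves silyl ester 16, hydrolysed to 17. The closest known reaction type is the Ireland–Claisen ring contraction of alkenyl lactone silyl ketene acetals, which must pass through a boat because C4, C5, the ring oxygen and C8 are held in one ring. Ring B is closed by this bond formation across the C6–C7 tether, in a bicyclo[2.2.2]octane-like array, suprafacially on both three-atom components. C5 is controlled by the C8 configuration, because C10 can only reach the face of the ketene acetal over which the axial alkenyl group stands; this puts H5 cis to the C7 isopropyl group. C10 is controlled by the (E)-alkene geometry together with the enforced boat: the C1 chain ends cis to the carboxyl group and the methyl group cis to H5. The step needs O- and not C-silylation and no self-condensation of the lactone enolate, which the internal quench with TBSCl/HMPA secures, and it needs the alkenyl group axial, which the cis-lactone provides because the isopropyl group is then equatorial.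

Step 8
Reactants: 17 (1S,2R,5R)-2-[3-(benzyloxy)propyl]-2-methyl-5-(propan-2-yl)cyclohex-3-ene-1-carboxylic acid
Product: 18 methyl (1S,2R,5R)-2-[3-(benzyloxy)propyl]-2-methyl-5-(propan-2-yl)cyclohex-3-ene-1-carboxylate
Conditions: Me3SiCHN2, PhMe/MeOH, 0 °C → rt
Reagents that add atoms: (trimethylsilyl)diazomethane, C[Si](C)(C)C=[N+]=[N-]
Why: Mild O-methylation of the hindered acid without base, so C5 is not at risk; the ester is needed because borane would reduce the free acid in the next step.

Step 9
Reactants: 18 methyl (1S,2R,5R)-2-[3-(benzyloxy)propyl]-2-methyl-5-(propan-2-yl)cyclohex-3-ene-1-carboxylate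
Product: 20 methyl (1S,2R,4S,5R)-2-[3-(benzyloxy)propyl]-4-hydroxy-2-methyl-5-(propan-2-yl)cyclohexane-1-carboxylate, via alkylborane 19 (not isolated)
Conditions: BH3·THF, THF, 0 °C → rt; then NaOH, H2O2, 0 °C
Reagents that add atoms: hydrogen peroxide, OO
Why: Hydroboration–oxidation; boron should add to C8 because C9 is neopentyl (next to the quaternary C10 on both faces), and from the face trans to the C7 isopropyl group, where only H7 flanks C8; the hindered ester is reduced much more slowly than the alkene is hydroborated.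

Step 10
Reactants: 20 methyl (1S,2R,4S,5R)-2-[3-(benzyloxy)propyl]-4-hydroxy-2-methyl-5-(propan-2-yl)cyclohexane-1-carboxylate
Product: 21 methyl (1S,2R,4S,5R)-2-[3-(benzyloxy)propyl]-4-[(tert-butyldimethylsilyl)oxy]-2-methyl-5-(propan-2-yl)cyclohexane-1-carboxylate
Conditions: TBSOTf, 2,6-lutidine, CH2Cl2, −78 → 0 °C
Reagents that add atoms: tert-butyldimethylsilyl trifluoromethanesulfonate, CC(C)(C)[Si](C)(C)OS(=O)(=O)C(F)(F)F
Why: Silylation of the hindered secondary alcohol with the reactive silyl triflate; C8 stays at the alcohol level so that C7 cannot epimerise before ring A is closed.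

Step 11
Reactants: 21 methyl (1S,2R,4S,5R)-2-[3-(benzyloxy)propyl]-4-[(tert-butyldimethylsilyl)oxy]-2-methyl-5-(propan-2-yl)cyclohexane-1-carboxylate
Product: 23 1-[(1S,2R,4S,5R)-2-[3-(benzyloxy)propyl]-4-[(tert-butyldimethylsilyl)oxy]-2-methyl-5-(propan-2-yl)cyclohexyl]ethan-1-one, via silyl ketone 22 (not isolated)
Conditions: Me3SiCH2Li, pentane/THF, 0 °C → rt; then MeOH, rt; aq. NH4Cl
Reagents that add atoms: (trimethylsilyl)methyllithium, [Li]C[Si](C)(C)C
Why: Acyl substitution of the ester by the silylmethyl anion stops at the ketone stage because the α-silyl ketone 22 is deprotonated at once on the silyl-bearing carbon, which also keeps C5 from enolising; methanol then cleaves the C–Si bond and leaves the methyl ketone (C15).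

Step 12
Reactants: 23 1-[(1S,2R,4S,5R)-2-[3-(benzyloxy)propyl]-4-[(tert-butyldimethylsilyl)oxy]-2-methyl-5-(propan-2-yl)cyclohexyl]ethan-1-one
Product: 24 1-[(1S,2R,4S,5R)-4-[(tert-butyldimethylsilyl)oxy]-2-(3-hydroxypropyl)-2-methyl-5-(propan-2-yl)cyclohexyl]ethan-1-one
Conditions: H2 (1 atm), 10% Pd/C, EtOAc, rt
Reagents that add atoms: none
Why: Hydrogenolysis of the benzyl ether at a stage without alkenes; the ketone and the silyl ether are inert under these neutral conditions.

Step 13
Reactants: 24 1-[(1S,2R,4S,5R)-4-[(tert-butyldimethylsilyl)oxy]-2-(3-hydroxypropyl)-2-methyl-5-(propan-2-yl)cyclohexyl]ethan-1-one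
Product: 25 3-[(1R,2S,4R,5S)-2-acetyl-5-[(tert-butyldimethylsilyl)oxy]-1-methyl-4-(propan-2-yl)cyclohexyl]propanal
Conditions: Dess–Martin periodinane, NaHCO3, CH2Cl2, 0 °C → rt
Reagents that add atoms: none
Why: Buffered Dess–Martin oxidation of the primary alcohol to the C3 aldehyde without acid or base, so the 1,6-keto aldehyde does not undergo aldol closure.

Step 14
Reactants: 25 3-[(1R,2S,4R,5S)-2-acetyl-5-[(tert-butyldimethylsilyl)oxy]-1-methyl-4-(propan-2-yl)cyclohexyl]propanal
Product: 26 tert-butyl{[(1S,2R,4R,5R)-5-(but-3-en-1-yl)-5-methyl-2-(propan-2-yl)-4-(prop-1-en-2-yl)cyclohexyl]oxy}dimethylsilane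
Conditions: Zn, CH2Br2, TiCl4, THF/CH2Cl2, 0 °C → rt
Reagents that add atoms: dibromomethane, BrCBr
Why: Takai–Lombardo methylenation converts both the aldehyde and the hindered methyl ketone into terminal alkenes; the reagent is non-basic, so C5 (α to the ketone) is not epimerised and no aldol reaction intervenes.

Step 15
Reactants: 26 tert-butyl{[(1S,2R,4R,5R)-5-(but-3-en-1-yl)-5-methyl-2-(propan-2-yl)-4-(prop-1-en-2-yl)cyclohexyl]oxy}dimethylsilane
Product: 27 tert-butyl{[(2S,3R,4aS,8aR)-5,8a-dimethyl-3-(propan-2-yl)-1,2,3,4,4a,7,8,8a-octahydronaphthalen-2-yl]oxy}dimethylsilane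
Conditions: second-generation Grubbs catalyst, (H2IMes)(PCy3)Cl2Ru=CHPh (5 mol %), CH2Cl2, 40 °C
Reagents that add atoms: none
Why: Ring-closing metathesis of the monosubstituted and the 1,1-disubstituted alkene, held cis on C10 and C5, closes ring A as the trisubstituted C3=C4 cyclohexene and gives the cis-fused octalin.

Step 16
Reactants: 27 tert-butyl{[(2S,3R,4aS,8aR)-5,8a-dimethyl-3-(propan-2-yl)-1,2,3,4,4a,7,8,8a-octahydronaphthalen-2-yl]oxy}dimethylsilane
Product: 28 the 3β,4β-epoxide of 27 (oxirane oxygen on the face of the C10 methyl group; 3S,4R,5S,7R,8S,10R in eudesmane numbering)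
Conditions: mCPBA, NaHCO3, CH2Cl2, 0 °C
Reagents that add atoms: 3-chloroperoxybenzoic acid, OOC(=O)c1cccc(Cl)c1
Why: Prilezhaev epoxidation on the convex β face; in the preferred conformer (isopropyl and silyloxy equatorial) the axial C10–C9 bond and ring B shield the α face of C3=C4.

Step 17
Reactants: 28 the 3β,4β-epoxide of 27
Product: 29 (1S,2S,4aR,6S,7R,8aS)-6-[(tert-butyldimethylsilyl)oxy]-1,4a-dimethyl-7-(propan-2-yl)decahydronaphthalene-1,2-diol
Conditions: HClO4 (0.1 M aq., cat.), THF/H2O, 0 °C → rt
Reagents that add atoms: water, O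
Why: Acid-catalysed epoxide hydrolysis following the Fürst–Plattner rule: water attacks the tertiary C4 from the α face with inversion and gives the trans-diaxial 3β,4α-diol, which sets C4 (S) with the methyl group equatorial.

Step 18
Reactants: 29 (1S,2S,4aR,6S,7R,8aS)-6-[(tert-butyldimethylsilyl)oxy]-1,4a-dimethyl-7-(propan-2-yl)decahydronaphthalene-1,2-diol
Product: 30 (1S,4aR,6S,7R,8aS)-6-[(tert-butyldimethylsilyl)oxy]-1-hydroxy-1,4a-dimethyl-7-(propan-2-yl)octahydronaphthalen-2(1H)-one
Conditions: IBX, DMSO, rt
Reagents that add atoms: none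
Why: IBX oxidises the secondary alcohol of a 1,2-diol to the α-hydroxy ketone without glycol cleavage; the tertiary hydroxyl cannot be oxidised.

Step 19
Reactants: 30 (1S,4aR,6S,7R,8aS)-6-[(tert-butyldimethylsilyl)oxy]-1-hydroxy-1,4a-dimethyl-7-(propan-2-yl)octahydronaphthalen-2(1H)-one
Product: 31 (1S,2R,4aR,6S,7R,8aS)-6-[(tert-butyldimethylsilyl)oxy]-1,4a-dimethyl-7-(propan-2-yl)decahydronaphthalene-1,2-diol
Conditions: NaBH4, MeOH, −40 → 0 °C
Reagents that add atoms: none
Why: Borohydride reduction with axial attack on the β face (only H1 and H5 are syn-axial there) gives the equatorial 3α-alcohol, cis to the axial C4 hydroxyl; this completes the net inversion at C3.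

Step 20
Reactants: 32 (2Z)-2-methylbut-2-enoic acid (angelic acid)
Product: 33 (2Z)-2-methylbut-2-en-1-ol
Conditions: LiAlH4, Et2O, 0 °C
Reagents that add atoms: none
Why: Hydride reduction of the carboxylic acid to the allylic alcohol; the trisubstituted alkene and its (Z)-geometry are not affected at low temperature.

Step 21
Reactants: 33 (2Z)-2-methylbut-2-en-1-ol
Product: 34 [(2R,3S)-2,3-dimethyloxiran-2-yl]methanol
Conditions: Ti(Oi-Pr)4 (10 mol %), D-(−)-diethyl tartrate (12 mol %), t-BuOOH, 4 Å MS, CH2Cl2, −20 °C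
Reagents that add atoms: tert-butyl hydroperoxide, CC(C)(C)OO
Why: Sharpless asymmetric epoxidation; the D-tartrate catalyst delivers oxygen to the face that gives the (2R,3S)-epoxy alcohol, and the cis relation of the two ring substituents follows from the (Z)-alkene. Any minor enantiomer becomes a separable diastereomer at 37.

Step 22
Reactants: 34 [(2R,3S)-2,3-dimethyloxiran-2-yl]methanol
Product: 35 (2S,3S)-2,3-dimethyloxirane-2-carboxylic acid
Conditions: TEMPO (10 mol %), PhI(OAc)2, MeCN/H2O (1:1), rt
Reagents that add atoms: water, O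
Why: Oxoammonium oxidation of the primary alcohol through the aldehyde hydrate to the acid at neutral pH, which the epoxide tolerates; the C2 descriptor changes from R to S only because the substituent priorities change.

Step 23
Reactants: 31 (1S,2R,4aR,6S,7R,8aS)-6-[(tert-butyldimethylsilyl)oxy]-1,4a-dimethyl-7-(propan-2-yl)decahydronaphthalene-1,2-diol; 35 (2S,3S)-2,3-dimethyloxirane-2-carboxylic acid
Product: 37 (1S,2R,4aR,6S,7R,8aS)-6-[(tert-butyldimethylsilyl)oxy]-1-hydroxy-1,4a-dimethyl-7-(propan-2-yl)decahydronaphthalen-2-yl (2S,3S)-2,3-dimethyloxirane-2-carboxylate, via mixed anhydride 36 (not isolated)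
Conditions: 35, 2,4,6-trichlorobenzoyl chloride, Et3N, THF, rt; then 31, DMAP, PhMe, rt
Reagents that add atoms: none
Why: Yamaguchi esterification; the mixed anhydride of the α-quaternary acid acylates the equatorial secondary C3 hydroxyl, while the axial tertiary C4 hydroxyl is too hindered to compete.

Step 24
Reactants: 37 (1S,2R,4aR,6S,7R,8aS)-6-[(tert-butyldimethylsilyl)oxy]-1-hydroxy-1,4a-dimethyl-7-(propan-2-yl)decahydronaphthalen-2-yl (2S,3S)-2,3-dimethyloxirane-2-carboxylate
Product: 38 (1S,2R,4aR,6S,7R,8aS)-1-(acetyloxy)-6-[(tert-butyldimethylsilyl)oxy]-1,4a-dimethyl-7-(propan-2-yl)decahydronaphthalen-2-yl (2S,3S)-2,3-dimethyloxirane-2-carboxylate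
Conditions: Ac2O, DMAP, Et3N, CH2Cl2, 40 °C
Reagents that add atoms: acetic anhydride, CC(=O)OC(C)=O
Why: DMAP-catalysed acetylation of the tertiary alcohol through the N-acetylpyridinium ion; the basic, non-Lewis-acidic conditions spare the epoxide and the silyl ether, and the bulky neighbouring ester is a poor migrating group.

Step 25
Reactants: 38 (1S,2R,4aR,6S,7R,8aS)-1-(acetyloxy)-6-[(tert-butyldimethylsilyl)oxy]-1,4a-dimethyl-7-(propan-2-yl)decahydronaphthalen-2-yl (2S,3S)-2,3-dimethyloxirane-2-carboxylate
Product: 39 (1S,2R,4aR,6S,7R,8aS)-1-(acetyloxy)-6-hydroxy-1,4a-dimethyl-7-(propan-2-yl)decahydronaphthalen-2-yl (2S,3S)-2,3-dimethyloxirane-2-carboxylate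
Conditions: HF·pyridine, pyridine, THF, 0 °C → rt
Reagents that add atoms: none
Why: Fluoride-driven cleavage of the Si–O bond; buffering with pyridine keeps the medium mild enough for the glycidic ester and the tertiary acetate, and no free hydroxyl is formed next to an ester.

Step 26
Reactants: 39 (1S,2R,4aR,6S,7R,8aS)-1-(acetyloxy)-6-hydroxy-1,4a-dimethyl-7-(propan-2-yl)decahydronaphthalen-2-yl (2S,3S)-2,3-dimethyloxirane-2-carboxylate
Product: 40 (1S,2R,4aR,7R,8aS)-1-(acetyloxy)-1,4a-dimethyl-6-oxo-7-(propan-2-yl)decahydronaphthalen-2-yl (2S,3S)-2,3-dimethyloxirane-2-carboxylate (CNP0221066.1)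
Conditions: Dess–Martin periodinane, NaHCO3, CH2Cl2, 0 °C → rt
Reagents that add atoms: none
Why: Buffered Dess–Martin oxidation of the C8 alcohol to the ketone; C7 keeps its configuration, which in the cis-decalin is the equatorial, thermodynamically preferred one.

## Compound list

1 | pent-4-yn-1-ol | C#CCCCO | starting material
2 | 5-(benzyloxy)pent-1-yne | C#CCCCOCc1ccccc1 | intermediate
3 | [(1E)-5-(benzyloxy)-2-methylpent-1-en-1-yl]dimethylalane | C[Al](C)/C=C(\C)CCCOCc1ccccc1 | intermediate (not isolated)
4 | lithium [(1E)-5-(benzyloxy)-2-methylpent-1-en-1-yl](butyl)dimethylalanate | [Li+].CCCC[Al-](C)(C)/C=C(\C)CCCOCc1ccccc1 | intermediate (not isolated)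
5 | (2E)-6-(benzyloxy)-3-methylhex-2-en-1-ol | OC/C=C(\C)CCCOCc1ccccc1 | intermediate
6 | (2E)-6-(benzyloxy)-3-methylhex-2-enal | O=C/C=C(\C)CCCOCc1ccccc1 | intermediate
7 | (2Z)-4-methylpent-2-ene | C/C=C\C(C)C | starting material
8 | [(2Z)-4-methylpent-2-en-1-yl]potassium | [K+].[CH2-]/C=C\C(C)C | intermediate (not isolated)
9 | [(2Z)-4-methylpent-2-en-1-yl]bis[(1S,2R,3S,5S)-2,6,6-trimethylbicyclo[3.1.1]heptan-3-yl]borane | CC(C)/C=C\CB([C@H]1C[C@H]2C[C@@H]([C@@H]1C)C2(C)C)[C@H]1C[C@H]2C[C@@H]([C@@H]1C)C2(C)C | intermediate (not isolated)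
10 | (3S,4R,5E)-9-(benzyloxy)-6-methyl-3-(propan-2-yl)nona-1,5-dien-4-yl bis[(1S,2R,3S,5S)-2,6,6-trimethylbicyclo[3.1.1]heptan-3-yl]borinate | C=C[C@H](C(C)C)[C@@H](OB([C@H]1C[C@H]2C[C@@H]([C@@H]1C)C2(C)C)[C@H]1C[C@H]2C[C@@H]([C@@H]1C)C2(C)C)/C=C(\C)CCCOCc1ccccc1 | intermediate (not isolated)
11 | (3S,4R,5E)-9-(benzyloxy)-6-methyl-3-(propan-2-yl)nona-1,5-dien-4-ol | C=C[C@H](C(C)C)[C@@H](O)/C=C(\C)CCCOCc1ccccc1 | intermediate
12 | (4R,5R,6E)-10-(benzyloxy)-5-hydroxy-7-methyl-4-(propan-2-yl)dec-6-enal | O=CCC[C@H](C(C)C)[C@@H](O)/C=C(\C)CCCOCc1ccccc1 | intermediate (not isolated)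
13 | (5R,6R)-6-[(1E)-5-(benzyloxy)-2-methylpent-1-en-1-yl]-5-(propan-2-yl)oxan-2-ol (anomeric mixture) | OC1CC[C@H](C(C)C)[C@@H](O1)/C=C(\C)CCCOCc2ccccc2 | intermediate
14 | (5R,6R)-6-[(1E)-5-(benzyloxy)-2-methylpent-1-en-1-yl]-5-(propan-2-yl)oxan-2-one | O=C1CC[C@H](C(C)C)[C@@H](O1)/C=C(\C)CCCOCc2ccccc2 | intermediate
15 | tert-butyl({(2R,3R)-2-[(1E)-5-(benzyloxy)-2-methylpent-1-en-1-yl]-3-(propan-2-yl)-3,4-dihydro-2H-pyran-6-yl}oxy)dimethylsilane | CC(C)(C)[Si](C)(C)OC1=CC[C@H](C(C)C)[C@@H](O1)/C=C(\C)CCCOCc2ccccc2 | intermediate (not isolated)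
16 | tert-butyldimethylsilyl (1S,2R,5R)-2-[3-(benzyloxy)propyl]-2-methyl-5-(propan-2-yl)cyclohex-3-ene-1-carboxylate | CC(C)(C)[Si](C)(C)OC(=O)[C@H]1C[C@H](C(C)C)C=C[C@@]1(C)CCCOCc2ccccc2 | intermediate (not isolated)
17 | (1S,2R,5R)-2-[3-(benzyloxy)propyl]-2-methyl-5-(propan-2-yl)cyclohex-3-ene-1-carboxylic acid | OC(=O)[C@H]1C[C@H](C(C)C)C=C[C@@]1(C)CCCOCc2ccccc2 | intermediate
18 | methyl (1S,2R,5R)-2-[3-(benzyloxy)propyl]-2-methyl-5-(propan-2-yl)cyclohex-3-ene-1-carboxylate | COC(=O)[C@H]1C[C@H](C(C)C)C=C[C@@]1(C)CCCOCc2ccccc2 | intermediate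
19 | methyl (1S,2R,4S,5S)-2-[3-(benzyloxy)propyl]-4-boranyl-2-methyl-5-(propan-2-yl)cyclohexane-1-carboxylate (boron trans to the isopropyl group) | COC(=O)[C@H]1C[C@H](C(C)C)[C@@H](B)C[C@@]1(C)CCCOCc2ccccc2 | intermediate (not isolated)
20 | methyl (1S,2R,4S,5R)-2-[3-(benzyloxy)propyl]-4-hydroxy-2-methyl-5-(propan-2-yl)cyclohexane-1-carboxylate | COC(=O)[C@H]1C[C@H](C(C)C)[C@@H](O)C[C@@]1(C)CCCOCc2ccccc2 | intermediate
21 | methyl (1S,2R,4S,5R)-2-[3-(benzyloxy)propyl]-4-[(tert-butyldimethylsilyl)oxy]-2-methyl-5-(propan-2-yl)cyclohexane-1-carboxylate | COC(=O)[C@H]1C[C@H](C(C)C)[C@@H](O[Si](C)(C)C(C)(C)C)C[C@@]1(C)CCCOCc2ccccc2 | intermediate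
22 | 1-[(1S,2R,4S,5R)-2-[3-(benzyloxy)propyl]-4-[(tert-butyldimethylsilyl)oxy]-2-methyl-5-(propan-2-yl)cyclohexyl]-2-(trimethylsilyl)ethan-1-one | C[Si](C)(C)CC(=O)[C@H]1C[C@H](C(C)C)[C@@H](O[Si](C)(C)C(C)(C)C)C[C@@]1(C)CCCOCc2ccccc2 | intermediate (not isolated)
23 | 1-[(1S,2R,4S,5R)-2-[3-(benzyloxy)propyl]-4-[(tert-butyldimethylsilyl)oxy]-2-methyl-5-(propan-2-yl)cyclohexyl]ethan-1-one | CC(=O)[C@H]1C[C@H](C(C)C)[C@@H](O[Si](C)(C)C(C)(C)C)C[C@@]1(C)CCCOCc2ccccc2 | intermediate
24 | 1-[(1S,2R,4S,5R)-4-[(tert-butyldimethylsilyl)oxy]-2-(3-hydroxypropyl)-2-methyl-5-(propan-2-yl)cyclohexyl]ethan-1-one | CC(=O)[C@H]1C[C@H](C(C)C)[C@@H](O[Si](C)(C)C(C)(C)C)C[C@@]1(C)CCCO | intermediate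
25 | 3-[(1R,2S,4R,5S)-2-acetyl-5-[(tert-butyldimethylsilyl)oxy]-1-methyl-4-(propan-2-yl)cyclohexyl]propanal | CC(=O)[C@H]1C[C@H](C(C)C)[C@@H](O[Si](C)(C)C(C)(C)C)C[C@@]1(C)CCC=O | intermediate
26 | tert-butyl{[(1S,2R,4R,5R)-5-(but-3-en-1-yl)-5-methyl-2-(propan-2-yl)-4-(prop-1-en-2-yl)cyclohexyl]oxy}dimethylsilane | C=C(C)[C@H]1C[C@H](C(C)C)[C@@H](O[Si](C)(C)C(C)(C)C)C[C@@]1(C)CCC=C | intermediate
27 | tert-butyl{[(2S,3R,4aS,8aR)-5,8a-dimethyl-3-(propan-2-yl)-1,2,3,4,4a,7,8,8a-octahydronaphthalen-2-yl]oxy}dimethylsilane | CC1=CCC[C@]2(C)C[C@H](O[Si](C)(C)C(C)(C)C)[C@@H](C(C)C)C[C@@H]21 | intermediate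
28 | 3β,4β-epoxide of 27 (oxirane oxygen cis to the C10 methyl group; 3S,4R,5S,7R,8S,10R in eudesmane numbering) | C[C@]12O[C@H]1CC[C@]3(C)C[C@H](O[Si](C)(C)C(C)(C)C)[C@@H](C(C)C)C[C@@H]32 | intermediate
29 | (1S,2S,4aR,6S,7R,8aS)-6-[(tert-butyldimethylsilyl)oxy]-1,4a-dimethyl-7-(propan-2-yl)decahydronaphthalene-1,2-diol | C[C@@]1(O)[C@@H](O)CC[C@]2(C)C[C@H](O[Si](C)(C)C(C)(C)C)[C@@H](C(C)C)C[C@@H]21 | intermediate
30 | (1S,4aR,6S,7R,8aS)-6-[(tert-butyldimethylsilyl)oxy]-1-hydroxy-1,4a-dimethyl-7-(propan-2-yl)octahydronaphthalen-2(1H)-one | C[C@@]1(O)C(=O)CC[C@]2(C)C[C@H](O[Si](C)(C)C(C)(C)C)[C@@H](C(C)C)C[C@@H]21 | intermediate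
31 | (1S,2R,4aR,6S,7R,8aS)-6-[(tert-butyldimethylsilyl)oxy]-1,4a-dimethyl-7-(propan-2-yl)decahydronaphthalene-1,2-diol | C[C@@]1(O)[C@H](O)CC[C@]2(C)C[C@H](O[Si](C)(C)C(C)(C)C)[C@@H](C(C)C)C[C@@H]21 | intermediate
32 | (2Z)-2-methylbut-2-enoic acid (angelic acid) | C/C=C(/C)C(=O)O | starting material
33 | (2Z)-2-methylbut-2-en-1-ol | C/C=C(/C)CO | intermediate
34 | [(2R,3S)-2,3-dimethyloxiran-2-yl]methanol | OC[C@@]1(C)O[C@H]1C | intermediate
35 | (2S,3S)-2,3-dimethyloxirane-2-carboxylic acid | OC(=O)[C@@]1(C)O[C@H]1C | intermediate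
36 | (2S,3S)-2,3-dimethyloxirane-2-carboxylic 2,4,6-trichlorobenzoic anhydride | O=C(OC(=O)[C@@]1(C)O[C@H]1C)c1c(Cl)cc(Cl)cc1Cl | intermediate (not isolated)
37 | (1S,2R,4aR,6S,7R,8aS)-6-[(tert-butyldimethylsilyl)oxy]-1-hydroxy-1,4a-dimethyl-7-(propan-2-yl)decahydronaphthalen-2-yl (2S,3S)-2,3-dimethyloxirane-2-carboxylate | C[C@@]1(O)[C@H](OC(=O)[C@@]2(C)O[C@H]2C)CC[C@]2(C)C[C@H](O[Si](C)(C)C(C)(C)C)[C@@H](C(C)C)C[C@@H]21 | intermediate
38 | (1S,2R,4aR,6S,7R,8aS)-1-(acetyloxy)-6-[(tert-butyldimethylsilyl)oxy]-1,4a-dimethyl-7-(propan-2-yl)decahydronaphthalen-2-yl (2S,3S)-2,3-dimethyloxirane-2-carboxylate | CC(=O)O[C@]1(C)[C@H](OC(=O)[C@@]2(C)O[C@H]2C)CC[C@]2(C)C[C@H](O[Si](C)(C)C(C)(C)C)[C@@H](C(C)C)C[C@@H]21 | intermediate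
39 | (1S,2R,4aR,6S,7R,8aS)-1-(acetyloxy)-6-hydroxy-1,4a-dimethyl-7-(propan-2-yl)decahydronaphthalen-2-yl (2S,3S)-2,3-dimethyloxirane-2-carboxylate | CC(=O)O[C@]1(C)[C@H](OC(=O)[C@@]2(C)O[C@H]2C)CC[C@]2(C)C[C@H](O)[C@@H](C(C)C)C[C@@H]21 | intermediate
40 | (1S,2R,4aR,7R,8aS)-1-(acetyloxy)-1,4a-dimethyl-6-oxo-7-(propan-2-yl)decahydronaphthalen-2-yl (2S,3S)-2,3-dimethyloxirane-2-carboxylate | CC(=O)O[C@]1(C)[C@H](OC(=O)[C@@]2(C)O[C@H]2C)CC[C@]2(C)CC(=O)[C@@H](C(C)C)C[C@@H]21 | target

## Step count and least certain steps

Total: 26 steps. Longest linear sequence: 23 steps (steps 1–19 and 23–26); the epoxy acid branch (steps 20–22) joins at step 23.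

**Step 7 (key step).** The lactone enolate may be C-silylated or may condense with unreacted lactone before it is trapped. The rearrangement itself may also be slow, because it builds a quaternary centre through a strained boat, so that desilylation back to 14 or thermal decomposition of the ketene acetal competes. Fallback: from 11, acylation with acryloyl chloride and Et3N gives the acrylate ester F1, and ring-closing metathesis with the second-generation Grubbs catalyst gives the dihydropyranone F2. Conjugate reduction of F2 with LiBH(s-Bu)3 at −78 °C and trapping of the resulting lactone enolate with TBSCl/HMPA would give ketene acetal 15 without an amide base, and the route continues from 15 as in step 7.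

**Step 4.** The (Z)-allylpotassium may lose its geometry before it is borylated, and the hindered γ-isopropyl reagent may add slowly to the β,β-disubstituted enal. Either would erode the syn selectivity and the enantioselectivity. Fallback: from 6, an Evans syn-aldol reaction with commercial (4R)-4-benzyl-3-(3-methylbutanoyl)-1,3-oxazolidin-2-one (Bu2BOTf, Et3N) gives the aldol adduct F3. Silylation (TBSOTf, 2,6-lutidine) gives the silyl ether F4, reduction with LiBH4 gives the primary alcohol F5, Dess–Martin oxidation gives the aldehyde F6 and Wittig methylenation (Ph3P=CH2) gives the silyl ether F7. Bu4NF then releases 11.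

**Step 9.** Boron may add in part to C9, since C8 is itself flanked by the isopropyl-bearing carbon, and long reaction times on the hindered alkene may let the ester be reduced.

**Step 17.** The protonated epoxide may ionise at C4 and lose a proton to give allylic alcohols, water may add with partial retention or at C3, and the silyl ether may be partly cleaved. Fallback: from 27, Woodward cis-hydroxylation (I2, AgOAc, wet AcOH) proceeds by iodoacetoxylation from the β face and neighbouring-group displacement at C3. It places both oxygens on the α face and gives the hydroxy acetate F8 (3α-hydroxy, 4α-acetoxy). Methanolysis (K2CO3, MeOH) gives 31 and bypasses 28–30.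

**Step 24.** The axial tertiary hydroxyl may be acylated too slowly. Under base the epoxy ester may also migrate to the C4 oxygen and the freed C3 hydroxyl be acetylated, which would exchange the two esters. Fallback: from 31, MeC(OMe)3 with pyridinium 4-toluenesulfonate gives the cyclic orthoacetate F9. Its hydrolysis in aqueous acetic acid opens to the axial ester and gives the hydroxy acetate F8. Immediate Yamaguchi esterification of F8 with 35 (through 36) then gives 38.

## Further compounds

F1 | step 7 | (3S,4R,5E)-9-(benzyloxy)-6-methyl-3-(propan-2-yl)nona-1,5-dien-4-yl prop-2-enoate | C=C[C@H](C(C)C)[C@@H](OC(=O)C=C)/C=C(\C)CCCOCc1ccccc1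
F2 | step 7 | (5S,6R)-6-[(1E)-5-(benzyloxy)-2-methylpent-1-en-1-yl]-5-(propan-2-yl)-5,6-dihydro-2H-pyran-2-one | O=C1C=C[C@H](C(C)C)[C@@H](O1)/C=C(\C)CCCOCc2ccccc2
F3 | step 4 | (4R)-4-benzyl-3-[(2R,3S,4E)-8-(benzyloxy)-3-hydroxy-5-methyl-2-(propan-2-yl)oct-4-enoyl]-1,3-oxazolidin-2-one | O=C(N1[C@H](Cc2ccccc2)COC1=O)[C@H](C(C)C)[C@@H](O)/C=C(\C)CCCOCc1ccccc1
F4 | step 4 | tert-butyldimethylsilyl ether of F3 at the C3 hydroxyl of the acyl chain | O=C(N1[C@H](Cc2ccccc2)COC1=O)[C@H](C(C)C)[C@@H](O[Si](C)(C)C(C)(C)C)/C=C(\C)CCCOCc1ccccc1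
F5 | step 4 | (2S,3S,4E)-8-(benzyloxy)-3-[(tert-butyldimethylsilyl)oxy]-5-methyl-2-(propan-2-yl)oct-4-en-1-ol | OC[C@H](C(C)C)[C@@H](O[Si](C)(C)C(C)(C)C)/C=C(\C)CCCOCc1ccccc1
F6 | step 4 | (2R,3S,4E)-8-(benzyloxy)-3-[(tert-butyldimethylsilyl)oxy]-5-methyl-2-(propan-2-yl)oct-4-enal | O=C[C@H](C(C)C)[C@@H](O[Si](C)(C)C(C)(C)C)/C=C(\C)CCCOCc1ccccc1
F7 | step 4 | tert-butyldimethylsilyl ether of 11 | C=C[C@H](C(C)C)[C@@H](O[Si](C)(C)C(C)(C)C)/C=C(\C)CCCOCc1ccccc1
F8 | step 17 | (1S,2R,4aR,6S,7R,8aS)-6-[(tert-butyldimethylsilyl)oxy]-2-hydroxy-1,4a-dimethyl-7-(propan-2-yl)decahydronaphthalen-1-yl acetate | CC(=O)O[C@]1(C)[C@H](O)CC[C@]2(C)C[C@H](O[Si](C)(C)C(C)(C)C)[C@@H](C(C)C)C[C@@H]21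
F9 | step 24 | cyclic methyl orthoacetate of cis-diol 31 (2-methoxy-2-methyl-1,3-dioxolane fused at C3 and C4, mixture at the orthoester carbon) | COC1(C)O[C@]2(C)[C@H](O1)CC[C@]3(C)C[C@H](O[Si](C)(C)C(C)(C)C)[C@@H](C(C)C)C[C@@H]32
A1 | alternative 1 | Diels–Alder adduct: cis-fused decalin with C1 ketone, C8 tert-butyldimethylsilyl ether, C6=C7 alkene and C3/C4 acetonide | O3[C@]1(C)[C@H](OC3(C)C)CC(=O)[C@]2(C)C[C@H](O[Si](C)(C)C(C)(C)C)C(C(C)C)=C[C@@H]21
A2 | alternative 1 | acyclic trienone: isopropenyl ketone tethered through the C3/C4 acetonide to the (1E,3E)-1-silyloxy-2-isopropylbutadiene | O1[C@@](C)(/C=C/C(C(C)C)=C/O[Si](C)(C)C(C)(C)C)[C@H](OC1(C)C)CC(=O)C(C)=C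
A3 | alternative 2 | cis-fused 3,4-cis-diol with C8 dioxolane | O[C@]1(C)[C@H](O)CC[C@]2(C)CC3(OCCO3)[C@@H](C(C)C)C[C@@H]21
A4 | alternative 2 | ring B keto aldehyde with C8 dioxolane (C4 methyl ketone and C3 aldehyde) | CC(=O)[C@H]1C[C@H](C(C)C)C2(OCCO2)C[C@@]1(C)CCC=O
A5 | alternative 3 | cis-fused 4-hydroxy-3,8-diketone | O[C@]1(C)C(=O)CC[C@]2(C)CC(=O)[C@@H](C(C)C)C[C@@H]21
A6 | alternative 3 | 3-methylcyclohex-2-enone carrying at C4 the 2-hydroxy-3-oxopent-4-en-2-yl (vinyl ketone) chain and at C6 the isopropyl group | C=CC(=O)[C@@](C)(O)[C@H]1C[C@H](C(C)C)C(=O)C=C1C
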